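**Plan**
- Enabling feature: on the cyclohexane ring the C1 hydroxyl and the C4 chlorine are cis-1,4, and the C5 bromine is trans to that chlorine. A C1–O–C4 bridge (a 7-oxabicyclo[2.2.1]heptane) can therefore hold the place of chloride and push bromine to the other face.
- Retrosynthetic cuts, in order: O–Si at C10; C7=CH2 (back to a C7 ketone); C4–Cl (exchanged for the C4–O bridge bond); C7–C8 (bridgehead aldehyde plus side-chain Grignard reagent); C4–O and C5–Br together (back to a C4=C5 cyclohexenol); C10–C11 in the side chain.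
- Forward: the carbocycle comes from an arene by Birch reduction and the temporary oxolane ring closes in step 5. The C8–C13 chain is joined to C7 in step 15, the bridge is reopened to C4–Cl in step 17, and the last carbon is added in step 18.
- Stereochemistry: C1 comes from a Sharpless asymmetric epoxidation. C4 and C5 are relayed from C1 by the tether and anti addition. C4 is kept by double inversion through the bromonium ion. C10 comes from a Sharpless kinetic resolution.

Key step: step 5

Numbering used throughout: ring C1 (carbinol), C2, C3, C4 (CH3, Cl), C5 (Br), C6; chain C7 (bears the exocyclic CH2), C8, C9, C10 (carbinol), C11 (isopropenyl carbon).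

Assumption: both tartrate-controlled steps follow the normal sense of induction of L-(+)-tartrates, that is, 2S epoxy alcohols from primary allylic alcohols (as with geraniol) and faster consumption of the S enantiomer of a secondary allylic alcohol.

**Ring fragment (steps 1–7)**

Step 1
Reactants: 1 4-methylbenzyl alcohol
Product: 2 (4-methylcyclohexa-1,4-dien-1-yl)methanol
Conditions: n-BuLi (1.0 equiv), THF, −78 °C; then Li (in portions until the blue colour just persists), NH3(l), t-BuOH, −78 to −33 °C; NH4Cl
Reagents that add atoms: none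
Why: Birch reduction of a 1,4-dialkyl-type arene leaves both donor substituents on the remaining double bonds, and using the preformed lithium alkoxide with t-BuOH as the only proton source protects the benzylic C–O bond from reductive cleavage.

Step 2
Reactants: 2 (4-methylcyclohexa-1,4-dien-1-yl)methanol
Product: 3 [(1S,6S)-4-methyl-7-oxabicyclo[4.1.0]hept-3-en-1-yl]methanol
Conditions: Ti(OiPr)4 (10 mol %), L-(+)-diethyl tartrate (12 mol %), t-BuOOH, 4 Å MS, CH2Cl2, −20 °C
Reagents that add atoms: tert-butyl hydroperoxide, CC(C)(C)OO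
Why: Katsuki–Sharpless asymmetric epoxidation touches only the alkene that carries the titanium-bound CH2OH, and L-(+)-tartrate places oxygen on the face that makes C1 S (the S centre formed at C2 is erased in step 3).

Step 3
Reactants: 3 [(1S,6S)-4-methyl-7-oxabicyclo[4.1.0]hept-3-en-1-yl]methanol
Product: 4 (1S)-1-(hydroxymethyl)-4-methylcyclohex-3-en-1-ol
Conditions: LiAlH4, THF, 0 °C to rt; H2O
Reagents that add atoms: none
Why: Hydride opens the trisubstituted epoxide by SN2 attack at the secondary carbon C2, so the C1–O bond and the S configuration at C1 stay untouched and a 1,2-diol with a tertiary carbinol results.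

Step 4
Reactants: 4 (1S)-1-(hydroxymethyl)-4-methylcyclohex-3-en-1-ol; 5 benzoyl chloride
Product: 6 [(1S)-1-hydroxy-4-methylcyclohex-3-en-1-yl]methyl benzoate
Conditions: pyridine, CH2Cl2, 0 °C
Reagents that add atoms: none
Why: Acylation distinguishes cleanly between a primary and a tertiary hydroxyl, and the resulting ester oxygen is too poor a nucleophile to compete in step 5.

Step 5
Reactants: 6 [(1S)-1-hydroxy-4-methylcyclohex-3-en-1-yl]methyl benzoate
Product: 7 [(1S,3R,4R)-3-bromo-4-methyl-7-oxabicyclo[2.2.1]heptan-1-yl]methyl benzoate (O bridges C1 and C4; Br at C5 is endo, anti to the bridge)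
Conditions: N-bromosuccinimide (1.1 equiv), CH2Cl2, 0 °C to rt, dark
Reagents that add atoms: N-bromosuccinimide, O=C1CCC(=O)N1Br
Why: NBS hands Br+ reversibly to both faces of C4=C5, but only the bromonium ion on the face opposite the C1 hydroxyl is consumed, because in a boat conformation that oxygen reaches across the ring and opens the ion from the rear at C4, making C4–O and leaving C5–Br in one anti addition. The closest known reaction type is the bromoetherification of cyclohex-3-en-1-ols such as terpinen-4-ol, which gives bromo-1,4-cineoles. The new oxolane ring O–C1–C2–C3–C4 closes in the 5-exo mode (the C4–C5 bond stays outside it), and this single closure turns the cyclohexene into the 7-oxabicyclo[2.2.1]heptane. C4 becomes R because the tethered oxygen can arrive only on the face on which it sits at C1, and C5 becomes R because rear-side opening leaves bromine on the opposite face, endo and anti to the bridge. The step needs regioselectivity for C4, secured by the methyl group (Markovnikov carbon; attack at C5 would give a strained oxetane bridge), and chemoselectivity for the tertiary hydroxyl, secured by keeping the primary oxygen as a benzoate so that it cannot close a 2-oxabicyclo[2.2.2]octane from the other face.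

Step 6
Reactants: 7 [(1S,3R,4R)-3-bromo-4-methyl-7-oxabicyclo[2.2.1]heptan-1-yl]methyl benzoate
Product: 8 [(1S,3R,4R)-3-bromo-4-methyl-7-oxabicyclo[2.2.1]heptan-1-yl]methanol
Conditions: K2CO3 (0.2 equiv), MeOH, rt
Reagents that add atoms: none
Why: Base-catalysed transesterification frees the primary alcohol, while the endo bromide on the rigid bicycle has no antiperiplanar hydrogen and a shielded rear side, so neither E2 nor SN2 competes.

Step 7
Reactants: 8 [(1S,3R,4R)-3-bromo-4-methyl-7-oxabicyclo[2.2.1]heptan-1-yl]methanol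
Product: 9 (1S,3R,4R)-3-bromo-4-methyl-7-oxabicyclo[2.2.1]heptane-1-carbaldehyde
Conditions: Dess–Martin periodinane, CH2Cl2, 0 °C to rt
Reagents that add atoms: none
Why: Dess–Martin oxidation stops at the aldehyde, which has no α-hydrogen and so can neither enolise nor epimerise.

**Side chain (steps 8–14)**

Step 8
Reactants: 10 propane-1,3-diol
Product: 11 3-[(tert-butyldimethylsilyl)oxy]propan-1-ol
Conditions: NaH (1.0 equiv), THF, rt; then TBSCl (1.0 equiv)
Reagents that add atoms: tert-butyldimethylsilyl chloride, CC(C)(C)[Si](C)(C)Cl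
Why: Silylation of a symmetrical diol through its sparingly soluble monosodium alkoxide is the standard way to stop at the mono ether.

Step 9
Reactants: 11 3-[(tert-butyldimethylsilyl)oxy]propan-1-ol
Product: 12 3-[(tert-butyldimethylsilyl)oxy]propanal
Conditions: Dess–Martin periodinane, CH2Cl2, 0 °C to rt
Reagents that add atoms: none
Why: Dess–Martin oxidation is neutral enough to avoid β-elimination of the silyloxy group from the aldehyde.

Step 10
Reactants: 12 3-[(tert-butyldimethylsilyl)oxy]propanal; 13 2-bromopropene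
Product: 15 rac-5-[(tert-butyldimethylsilyl)oxy]-2-methylpent-1-en-3-ol, via isopropenylmagnesium bromide 14 (not isolated)
Conditions: Mg, THF, rt; then 12, −78 to 0 °C; aq NH4Cl
Reagents that add atoms: none
Why: Grignard 1,2-addition of the isopropenyl nucleophile to the aldehyde forms C10–C11 and gives C10 in racemic form, to be resolved in step 11.

Step 11
Reactants: 15 rac-5-[(tert-butyldimethylsilyl)oxy]-2-methylpent-1-en-3-ol
Product: 16 (3R)-5-[(tert-butyldimethylsilyl)oxy]-2-methylpent-1-en-3-ol
Conditions: Ti(OiPr)4 (15 mol %), L-(+)-diisopropyl tartrate (18 mol %), t-BuOOH (0.6 equiv), 4 Å MS, CH2Cl2, −20 °C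
Reagents that add atoms: none
Why: In a Sharpless kinetic resolution with L-(+)-tartrate the S enantiomer of a 2-methylalk-1-en-3-ol is epoxidised much faster, so stopping a little beyond half conversion should leave the R alcohol (C10 of the target) enantiomerically pure.

Step 12
Reactants: 16 (3R)-5-[(tert-butyldimethylsilyl)oxy]-2-methylpent-1-en-3-ol
Product: 17 (3R)-3,5-bis[(tert-butyldimethylsilyl)oxy]-2-methylpent-1-ene
Conditions: TBSCl, imidazole, DMF, rt
Reagents that add atoms: tert-butyldimethylsilyl chloride, CC(C)(C)[Si](C)(C)Cl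
Why: Imidazole-promoted silylation protects the secondary allylic alcohol without touching any bond to C10.

Step 13
Reactants: 17 (3R)-3,5-bis[(tert-butyldimethylsilyl)oxy]-2-methylpent-1-ene
Product: 18 (3R)-3-[(tert-butyldimethylsilyl)oxy]-4-methylpent-4-en-1-ol
Conditions: camphorsulfonic acid (10 mol %), MeOH/CH2Cl2, 0 °C
Reagents that add atoms: none
Why: Acid-catalysed methanolysis of silyl ethers is governed by steric access, so the primary TBS ether is cleaved well before the hindered secondary one.

Step 14
Reactants: 18 (3R)-3-[(tert-butyldimethylsilyl)oxy]-4-methylpent-4-en-1-ol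
Product: 19 {[(3R)-5-bromo-2-methylpent-1-en-3-yl]oxy}(tert-butyl)dimethylsilane
Conditions: CBr4, PPh3, CH2Cl2, 0 °C
Reagents that add atoms: carbon tetrabromide, BrC(Br)(Br)Br
Why: The Appel reaction converts the primary alcohol into the bromide under neutral conditions that leave the allylic silyl ether and the alkene alone.

**Coupling and endgame (steps 15–19)**

Step 15
Reactants: 9 (1S,3R,4R)-3-bromo-4-methyl-7-oxabicyclo[2.2.1]heptane-1-carbaldehyde; 19 {[(3R)-5-bromo-2-methylpent-1-en-3-yl]oxy}(tert-butyl)dimethylsilane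
Product: 21 (4R)-1-[(1S,3R,4R)-3-bromo-4-methyl-7-oxabicyclo[2.2.1]heptan-1-yl]-4-[(tert-butyldimethylsilyl)oxy]-5-methylhex-5-en-1-ol (both C7 epimers), via side-chain Grignard reagent 20 (not isolated)
Conditions: 19, Mg, THF, rt; then 9, THF, −78 to 0 °C; aq NH4Cl
Reagents that add atoms: none
Why: Grignard addition to the non-enolisable aldehyde forms C7–C8 far faster than an alkylmagnesium halide attacks a secondary bromide, and the new C7 centre needs no control because step 16 removes it.

Step 16
Reactants: 21 (4R)-1-[(1S,3R,4R)-3-bromo-4-methyl-7-oxabicyclo[2.2.1]heptan-1-yl]-4-[(tert-butyldimethylsilyl)oxy]-5-methylhex-5-en-1-ol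
Product: 22 (4R)-1-[(1S,3R,4R)-3-bromo-4-methyl-7-oxabicyclo[2.2.1]heptan-1-yl]-4-[(tert-butyldimethylsilyl)oxy]-5-methylhex-5-en-1-one
Conditions: Dess–Martin periodinane, CH2Cl2, 0 °C to rt
Reagents that add atoms: none
Why: Dess–Martin oxidation merges both C7 epimers into one ketone and installs beside C1 the carbonyl group that step 17 relies on.

Step 17
Reactants: 22 (4R)-1-[(1S,3R,4R)-3-bromo-4-methyl-7-oxabicyclo[2.2.1]heptan-1-yl]-4-[(tert-butyldimethylsilyl)oxy]-5-methylhex-5-en-1-one
Product: 24 (4R)-1-[(1S,3R,4R)-3-bromo-4-chloro-1-hydroxy-4-methylcyclohexyl]-4-[(tert-butyldimethylsilyl)oxy]-5-methylhex-5-en-1-one, via dichloroboryl ether 23 (not isolated)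
Conditions: BCl3 (1.2 equiv), 2,6-di-tert-butyl-4-methylpyridine (0.3 equiv), CH2Cl2, −78 to −40 °C; pH 7 buffer
Reagents that add atoms: boron trichloride, ClB(Cl)Cl
Why: Proposed new method: BCl3 binds the C7 carbonyl oxygen and, on losing chloride, also the bridge oxygen (five-membered O=C7–C1–O chelate); of the two tertiary C–O bonds only C4–O can ionise, because a cation at C1 would sit next to the carbonyl group whereas the endo C5–Br bond lies almost antiperiplanar to C4–O and re-forms the bromonium ion of step 5, so the released chloride can enter only at the more substituted C4 and only from the face the oxygen has just left, giving net retention at C4 (Cl cis to the C1 oxygen, trans to Br) by double inversion; the closest known reaction types are the chelation-directed cleavage of ethers beside a carbonyl group with BCl3, the opening of 7-oxabicyclo[2.2.1]heptanes and cineoles with boron or hydrogen halides, and retentive substitution next to bromine by neighbouring-group participation, but their combination on a β-bromo bridged ether is without direct precedent.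

Step 18
Reactants: 24 (4R)-1-[(1S,3R,4R)-3-bromo-4-chloro-1-hydroxy-4-methylcyclohexyl]-4-[(tert-butyldimethylsilyl)oxy]-5-methylhex-5-en-1-one
Product: 25 (1S,3R,4R)-3-bromo-1-{(5R)-5-[(tert-butyldimethylsilyl)oxy]-6-methylhepta-1,6-dien-2-yl}-4-chloro-4-methylcyclohexan-1-ol
Conditions: Cp2TiMe2 (4 equiv), toluene/THF, 65 °C, dark
Reagents that add atoms: dimethyltitanocene Cp2TiMe2, C[Ti+2]C.c1cc[cH-]c1.c1cc[cH-]c1
Why: Petasis methylenation works through Cp2Ti=CH2, which adds to the ketone and cycloreverts to the alkene without any base, so the diequatorial halides see no E2 conditions and the free hydroxyl merely consumes part of the excess reagent.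

Step 19
Reactants: 25 (1S,3R,4R)-3-bromo-1-{(5R)-5-[(tert-butyldimethylsilyl)oxy]-6-methylhepta-1,6-dien-2-yl}-4-chloro-4-methylcyclohexan-1-ol
Product: 26 (1S,3R,4R)-3-bromo-4-chloro-1-[(5R)-5-hydroxy-6-methylhepta-1,6-dien-2-yl]-4-methylcyclohexan-1-ol (CNP0187094.2)
Conditions: HF·pyridine, pyridine, THF, 0 °C to rt
Reagents that add atoms: none
Why: Fluoride-driven cleavage of the Si–O bond under pyridine-buffered conditions spares the tertiary chloride, the secondary bromide and the tertiary allylic alcohol.

**Compound list**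
1 | 4-methylbenzyl alcohol | Cc1ccc(CO)cc1 | starting material
2 | (4-methylcyclohexa-1,4-dien-1-yl)methanol | CC1=CCC(CO)=CC1 | intermediate
3 | [(1S,6S)-4-methyl-7-oxabicyclo[4.1.0]hept-3-en-1-yl]methanol | OC[C@]12O[C@H]1CC(C)=CC2 | intermediate
4 | (1S)-1-(hydroxymethyl)-4-methylcyclohex-3-en-1-ol | OC[C@]1(O)CCC(C)=CC1 | intermediate
5 | benzoyl chloride | O=C(Cl)c1ccccc1 | starting material
6 | [(1S)-1-hydroxy-4-methylcyclohex-3-en-1-yl]methyl benzoate | O=C(OC[C@]1(O)CCC(C)=CC1)c1ccccc1 | intermediate
7 | [(1S,3R,4R)-3-bromo-4-methyl-7-oxabicyclo[2.2.1]heptan-1-yl]methyl benzoate | O=C(OC[C@]1(O2)CC[C@]2(C)[C@H](Br)C1)c1ccccc1 | intermediate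
8 | [(1S,3R,4R)-3-bromo-4-methyl-7-oxabicyclo[2.2.1]heptan-1-yl]methanol | OC[C@]1(O2)CC[C@]2(C)[C@H](Br)C1 | intermediate
9 | (1S,3R,4R)-3-bromo-4-methyl-7-oxabicyclo[2.2.1]heptane-1-carbaldehyde | O=C[C@]1(O2)CC[C@]2(C)[C@H](Br)C1 | intermediate
10 | propane-1,3-diol | OCCCO | starting material
11 | 3-[(tert-butyldimethylsilyl)oxy]propan-1-ol | CC(C)(C)[Si](C)(C)OCCCO | intermediate
12 | 3-[(tert-butyldimethylsilyl)oxy]propanal | CC(C)(C)[Si](C)(C)OCCC=O | intermediate
13 | 2-bromopropene | C=C(C)Br | starting material
14 | isopropenylmagnesium bromide | C=C(C)[Mg]Br | intermediate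
15 | rac-5-[(tert-butyldimethylsilyl)oxy]-2-methylpent-1-en-3-ol | C=C(C)C(O)CCO[Si](C)(C)C(C)(C)C | intermediate
16 | (3R)-5-[(tert-butyldimethylsilyl)oxy]-2-methylpent-1-en-3-ol | C=C(C)[C@H](O)CCO[Si](C)(C)C(C)(C)C | intermediate
17 | (3R)-3,5-bis[(tert-butyldimethylsilyl)oxy]-2-methylpent-1-ene | C=C(C)[C@H](O[Si](C)(C)C(C)(C)C)CCO[Si](C)(C)C(C)(C)C | intermediate
18 | (3R)-3-[(tert-butyldimethylsilyl)oxy]-4-methylpent-4-en-1-ol | C=C(C)[C@H](O[Si](C)(C)C(C)(C)C)CCO | intermediate
19 | {[(3R)-5-bromo-2-methylpent-1-en-3-yl]oxy}(tert-butyl)dimethylsilane | C=C(C)[C@H](O[Si](C)(C)C(C)(C)C)CCBr | intermediate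
20 | {(3R)-3-[(tert-butyldimethylsilyl)oxy]-4-methylpent-4-en-1-yl}magnesium bromide | C=C(C)[C@H](O[Si](C)(C)C(C)(C)C)CC[Mg]Br | intermediate
21 | (4R)-1-[(1S,3R,4R)-3-bromo-4-methyl-7-oxabicyclo[2.2.1]heptan-1-yl]-4-[(tert-butyldimethylsilyl)oxy]-5-methylhex-5-en-1-ol, both C7 epimers | C=C(C)[C@H](O[Si](C)(C)C(C)(C)C)CCC(O)[C@]1(O2)CC[C@]2(C)[C@H](Br)C1 | intermediate
22 | (4R)-1-[(1S,3R,4R)-3-bromo-4-methyl-7-oxabicyclo[2.2.1]heptan-1-yl]-4-[(tert-butyldimethylsilyl)oxy]-5-methylhex-5-en-1-one | C=C(C)[C@H](O[Si](C)(C)C(C)(C)C)CCC(=O)[C@]1(O2)CC[C@]2(C)[C@H](Br)C1 | intermediate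
23 | dichloroboryl ether of 24 at the C1 oxygen | C=C(C)[C@H](O[Si](C)(C)C(C)(C)C)CCC(=O)[C@]1(OB(Cl)Cl)CC[C@@](C)(Cl)[C@H](Br)C1 | intermediate
24 | (4R)-1-[(1S,3R,4R)-3-bromo-4-chloro-1-hydroxy-4-methylcyclohexyl]-4-[(tert-butyldimethylsilyl)oxy]-5-methylhex-5-en-1-one | C=C(C)[C@H](O[Si](C)(C)C(C)(C)C)CCC(=O)[C@]1(O)CC[C@@](C)(Cl)[C@H](Br)C1 | intermediate
25 | (1S,3R,4R)-3-bromo-1-{(5R)-5-[(tert-butyldimethylsilyl)oxy]-6-methylhepta-1,6-dien-2-yl}-4-chloro-4-methylcyclohexan-1-ol | C=C(C)[C@H](O[Si](C)(C)C(C)(C)C)CCC(=C)[C@]1(O)CC[C@@](C)(Cl)[C@H](Br)C1 | intermediate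
26 | (1S,3R,4R)-3-bromo-4-chloro-1-[(5R)-5-hydroxy-6-methylhepta-1,6-dien-2-yl]-4-methylcyclohexan-1-ol | C=C(C)[C@H](O)CCC(=C)[C@]1(O)CC[C@@](C)(Cl)[C@H](Br)C1 | target

**Counts**
- Total step count: 19.
- Longest linear sequence: 12 steps (1–7, then 15–19). The side-chain branch (8–14, then 15–19) is equally long.

**Steps most likely to fail**

Step 17.
- Several processes could compete with the intended opening. The Lewis acid may ionise the allylic C10–O silyl ether instead of C4–O. The bromonium ion may lose a proton. It may also hand Br+ back to chloride (reversal of step 5) faster than chloride adds at C4.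
- The fallback uses known chemistry only. It sets out from 22 and returns at 24.
- Zn dust in AcOH/THF at rt carries out the reductive β-elimination by which alkenes stored as halo ethers are normally unmasked. It gives (4R)-4-[(tert-butyldimethylsilyl)oxy]-1-[(1S)-1-hydroxy-4-methylcyclohex-3-en-1-yl]-5-methylhex-5-en-1-one F1.
- (CF3CO)2O and pyridine then convert the C1 hydroxyl into a non-nucleophilic ester that cannot re-close, the trifluoroacetate F2.
- Intermolecular anti, Markovnikov bromochlorination of the more electron-rich ring alkene with NBS and Bu4NCl in CH2Cl2 at −78 °C gives the bromochloride trifluoroacetate F3.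
- NaHCO3 in MeOH removes the trifluoroacetyl group and delivers 24.
- The price is that the facial relay from C1 is lost, so a chromatographic separation of ring diastereomers would be needed.

Step 18.
- Methylenation may be slow at a carbonyl group flanked by a fully substituted carbinol carbon.
- During prolonged heating, titanium by-products in the trivalent state may reduce the vicinal dihalide by single-electron transfer.
- The fallback sets out from 24 and returns at 26, bypassing 25, by a Peterson olefination.
- Me3SiCH2MgCl with CeCl3 (3 equiv, THF, −78 to 0 °C) adds to the ketone. It gives (5R)-2-[(1S,3R,4R)-3-bromo-4-chloro-1-hydroxy-4-methylcyclohexyl]-5-[(tert-butyldimethylsilyl)oxy]-6-methyl-1-(trimethylsilyl)hept-6-en-2-ol F4.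
- Aqueous HF in MeCN at 0 °C then triggers the β-silicon-assisted elimination of Me3Si and OH and removes the TBS group in the same flask, giving 26.

Step 1.
- Reductive cleavage of the benzylic C–O bond may compete with ring reduction.
- The diene may re-aromatise on handling.
- The fallback sets out from benzoyl chloride 5 and returns at diol 4. It bypasses 1–3 and sets C1 by catalysis.
- O-benzoylation of commercial 2,2-dimethyl-1,3-dioxan-5-one (Et3N, DMAP cat., CH2Cl2) gives 2,2-dimethyl-4H-1,3-dioxin-5-yl benzoate F5.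
- Thermolysis in toluene at 120 °C (retro-hetero-Diels–Alder reaction) gives 2-(benzoyloxy)acrolein F6.
- An enantioselective, para-selective Diels–Alder reaction with isoprene follows, under iminium catalysis by a chiral 1,1'-binaphthyl-2,2'-diammonium salt of the appropriate handedness. It gives (1S)-1-formyl-4-methylcyclohex-3-en-1-yl benzoate F7.
- LiAlH4 in THF reduces the aldehyde and the ester together to 4.

**Further compounds**
F1 | step 17 | (4R)-4-[(tert-butyldimethylsilyl)oxy]-1-[(1S)-1-hydroxy-4-methylcyclohex-3-en-1-yl]-5-methylhex-5-en-1-one | C=C(C)[C@H](O[Si](C)(C)C(C)(C)C)CCC(=O)[C@]1(O)CCC(C)=CC1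
F2 | step 17 | (1S)-1-{(4R)-4-[(tert-butyldimethylsilyl)oxy]-5-methylhex-5-enoyl}-4-methylcyclohex-3-en-1-yl trifluoroacetate | C=C(C)[C@H](O[Si](C)(C)C(C)(C)C)CCC(=O)[C@]1(OC(=O)C(F)(F)F)CCC(C)=CC1
F3 | step 17 | (1S,3R,4R)-3-bromo-1-{(4R)-4-[(tert-butyldimethylsilyl)oxy]-5-methylhex-5-enoyl}-4-chloro-4-methylcyclohexyl trifluoroacetate | C=C(C)[C@H](O[Si](C)(C)C(C)(C)C)CCC(=O)[C@]1(OC(=O)C(F)(F)F)CC[C@@](C)(Cl)[C@H](Br)C1
F4 | step 18 | (5R)-2-[(1S,3R,4R)-3-bromo-4-chloro-1-hydroxy-4-methylcyclohexyl]-5-[(tert-butyldimethylsilyl)oxy]-6-methyl-1-(trimethylsilyl)hept-6-en-2-ol | C=C(C)[C@H](O[Si](C)(C)C(C)(C)C)CCC(O)(C[Si](C)(C)C)[C@]1(O)CC[C@@](C)(Cl)[C@H](Br)C1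
F5 | step 1 | 2,2-dimethyl-4H-1,3-dioxin-5-yl benzoate | CC1(C)OCC(OC(=O)c2ccccc2)=CO1
F6 | step 1 | 2-(benzoyloxy)acrolein | C=C(C=O)OC(=O)c1ccccc1
F7 | step 1 | (1S)-1-formyl-4-methylcyclohex-3-en-1-yl benzoate | O=C[C@]1(OC(=O)c2ccccc2)CCC(C)=CC1
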